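**The leftover.** Reckon first what second reagent remains once the substrate has gone, since the listed step from intermediate A to intermediate B takes second reagent.

| flask | substrate | partner | second reagent | third reagent | capture agent | remark | time |
|---|---|---|---|---|---|---|---|
| ash | 0.20 M | 0.13 M | 0.22 M (fed, over 15 s) | 0.12 M | 0.20 M | run made earlier; the fed solution adds 0.25 times the starting volume |  |
| cedar | 0.20 M | 0.20 M | 0.22 M (fed, over 15 s) | 0.12 M | 0.20 M | run made earlier; the fed solution adds 0.25 times the starting volume |  |
| alder | 0.40 M | 0.26 M | 0.22 M (fed, over 15 s) | 0.12 M | 0.20 M | run made earlier; the fed solution adds 0.25 times the starting volume |  |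
| flask | 0.20 M | 0.260 M | 0.220 M (fed, over 15 s) | 0.120 M | 0.200 M | the fed solution adds 0.25 times the starting volume | 25 min |

| run | time / min | target / % |
|---|---|---|
| ash | 6.00 | 5 |
| ash | 8.00 | 14 |
| ash | 10.0 | 17 |
| ash | 12.0 | 19 |
| ash | 15.0 | 22 |
| cedar | 6.00 | 10 |
| cedar | 8.00 | 15 |
| cedar | 10.0 | 19 |
| cedar | 12.0 | 21 |
| cedar | 15.0 | 24 |
| alder | 6.00 | 8 |
| alder | 8.00 | 15 |
| alder | 10.0 | 16 |
| alder | 12.0 | 15 |
| alder | 15.0 | 18 |

(each reading ± 2 percentage points)

- charges are per starting volume, the dose included; the dosed solution carries all of it
- on the list of suspects stand: intermediate B + capture agent -> trapped intermediate; second reagent + intermediate A -> intermediate B; third reagent + intermediate B -> target; substrate + partner -> intermediate A; substrate + second reagent -> side product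

- the best time, 25 min at the latest, for target
- the amount of target, in percent of the substrate charged, at that time

**The cost.** Each substrate that becomes side product costs one second reagent, and so does each that passes from intermediate A to intermediate B. For the flask the cover is 1.10: second reagent charged over substrate charged. It stands above one, so against second reagent, substrate is the limiting reagent.

**Seconds.** The feed takes 15 s, far shorter than the 6.00 min of the first ash reading, so the readings show a fully dosed flask.

**Minutes.** Cedar, with the flask's cover but less partner, 0.20 M against 0.260 M, reads 10 % at 6.00 min. From 10.0 min to 15.0 min it gains 5 percentage points. Alder, with a cover of 0.550, gains less over those minutes, 2 points, though each reading scatters by 2 points.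

**The limit.** No listed step takes target, so you look to 25 min. Cedar's gain carried straight on gives 34.0 %, your rough estimate for the flask.

**The result.** The forecast gives 25 min and 31 %, less than your estimate, holding that “no suspect step consumes it”. The flask gives 25.0 min and 35.8 %.

    intermediate B + capture agent → trapped intermediate (k = 0.0122 /M/s)
    second reagent + intermediate A → intermediate B (k = 0.0735 /M/s)
    third reagent + intermediate B → target (k = 0.0591 /M/s)
    substrate + partner → intermediate A (k = 0.0138 /M/s)
    substrate + second reagent → side product (k = 0.0151 /M/s)

**The neighbour.** In the flask at 25.0 min, target, side product, trapped intermediate and intermediate B together reach 94.7 %, under a cover of 110 %, with 14 % of the second reagent left. The neighbouring flask keeps the other charges and takes 0.055 M of second reagent, so its cover is 0.275, below one, which caps those products at 27.5 %. At 25.0 min it has 0.0087 % of its second reagent left. Target, side product, trapped intermediate and intermediate B sum to 27.5 %, target being 13.1 %, and intermediate A stands at 63.6 %.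

The runs come from a simulation for substances that don't exist.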